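Readings and results stem from a simulated flask with made-up constants; noise was put on by code.

- The flask holds 35 mM of starting material against 0.46 mM of free catalyst, so each catalyst must turn about 76.1 times to use it up, and a small loss of catalyst per turn adds up.

| setting | epsilon | delta | alpha | flask |
|---|---|---|---|---|
| starting material | 35 mM | 35 mM | 35 mM | 35 mM |
| coupling partner | 38.5 mM | 38.5 mM | 58 mM | 38.5 mM |
| capture agent | 3.5 mM | 3.5 mM | 3.5 mM | 3.50 mM |
| free catalyst | 0.31 mM | 0.69 mM | 0.46 mM | 0.46 mM |
| remark | run made earlier | run made earlier | run made earlier |  |

- epsilon (time / min: target / %, starting material / %): 2.00: 14, 88; 4.00: 23, 77; 6.00: 31, 71; 8.00: 34, 65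
- delta (time / min: target / %, starting material / %): 0.667: 10, 86; 1.33: 19, 81; 3.00: 37, 64; 8.00: 64, 33
- alpha (time / min: target / %, starting material / %): 1.00: 8, 88; 3.00: 27, 70; 5.00: 44, 56; 8.00: 58, 41

(each reading ± 1.5 percentage points)

- factor on the rate of making target when 20% of the starting material are converted if free catalyst is charged twice over
- factor on the rate when 20% of the starting material are converted if free catalyst is charged at 5.0 mM instead

- candidate steps: capture agent + catalyst intermediate B -> trapped intermediate; starting material + free catalyst -> catalyst intermediate A; catalyst intermediate A -> catalyst intermediate B; coupling partner + catalyst intermediate B <-> catalyst intermediate C; catalyst intermediate C -> free catalyst + target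

- Short rung: in the epsilon run, target climbs at 0.0450 /min of the charge between 2.00 min and 4.00 min. Reckoned on the charged catalyst, one round therefore takes about 0.197 min, the inverse of the turnover frequency.
- Middle rung: the epsilon run passes the mark of 20% conversion between 2.00 min and 4.00 min; you take the midpoint, 3.00 min, as a rough time for it, long after one round. You may therefore take the rate at the mark to follow the catalyst still working then.
- Long rung: capture agent takes catalyst intermediate B off-cycle as trapped intermediate, and you assume that the amount lost by a given conversion is the same for any charge. Across the mark the delta run climbs at 0.116 /min, which is 2.57 times the epsilon pace, on a charge 2.23 times the epsilon charge. Setting that gain equal to the ratio of the two charges, each less the loss, gives 0.0682 mM: this is L, the catalyst lost by the mark, a reading that carries the scatter. Reckoned at that pace, the epsilon charge has a lifetime of about 13.6 min, longer than the mark takes.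
- In this flask, by your reckoning, about 0.392 mM still works at the mark. Your own reckoning gives 2.17 for the doubled charge and 12.6 for 5.0 mM. The forecast says 2.18 and 12, holding that “loss scales with product, not catalyst”, and its ratio stands below yours.

- The flask gives 2.24 and 13.6, and the forecast is right within the margins.

    capture agent + catalyst intermediate B → trapped intermediate (k = 2.50 /M/s)
    starting material + free catalyst → catalyst intermediate A (k = 10.0 /M/s)
    catalyst intermediate A → catalyst intermediate B (k = 0.480 /s)
    coupling partner + catalyst intermediate B ⇌ catalyst intermediate C (K = 53.0 /M, k = 27.0 /M/s)
    catalyst intermediate C → free catalyst + target (k = 1.30 /s)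

- In this flask, one percent more on the rate constant of the capture step changes the rate by −0.23 percent, and L is 17.4% of the catalyst reckoned as working at the mark. Carried to the flask with 5.0 mM, L is 1.36% of the charge, and that flask's rate stands at 13.6 times this flask's rate on 10.9 times the charge.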